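**Plan**
1. Retrosynthesis: the eighteen O-methyl groups and the two ester carbons on ring A come off last. Ring A is then cut at the two ring bonds that join each hydroxyl-bearing carbon next to the ether carbon to its neighbouring CH carbon, giving an aryloxymalonate and 3-oxoglutarate. The bond from the ring-A ether carbon to oxygen goes back to O-alkylation of the ring-B phenol with chloromalonate.
2. The B–H heptamer is cut at its six diaryl ether bonds. The two most hindered ones (ring D to ring E and ring F to ring G, each at a ring-D or ring-F carbon flanked by two methoxy-bearing carbons) are made once, on monomers, inside a two-ring bromo-aldehyde block.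
3. Forward: ring-B chlorophenol + ring-C bromo-aldehyde, Baeyer–Villiger; + two-ring block (rings D, E), Baeyer–Villiger; + two-ring block (rings F, G), Baeyer–Villiger; + ring-H bromide. Each formyl group is carried through a coupling and then becomes the next phenol.
4. A chlorine on ring B, inert in all copper steps, is then exchanged for hydroxyl. O-alkylation, closure of ring A (the only ring formed in the synthesis), ester removal and ether cleavage follow.
5. Enabling feature: ring A is a benzene-1,3,5-triol whose ether oxygen sits on the carbon between two hydroxyl-bearing carbons. That carbon and its two neighbours therefore map onto an aryloxymalonate, and the other three ring carbons onto 3-oxoglutarate.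
6. Stereochemistry: the target has no stereocentre and no stereogenic double bond, so nothing has to be set.

Key step: step 13

Assumption and notation: rings are lettered A to H along the SMILES string of the target. On rings B to H, positions are counted from the carbon bearing the oxygen to the preceding ring; on ring A, from the carbon bearing the ether oxygen. Ring B carries oxygen substituents at positions 3 and 4 and the oxygen to ring C at position 5. Rings C, E and G carry oxygen substituents at positions 3 to 5 and the oxygen to the following ring at position 6. Rings D and F carry oxygen substituents at positions 3 and 5 and the oxygen to the following ring at position 4. Ring H is a 3,4,5-trioxygenated phenoxy group. The diaryl ether axes are taken as freely rotating, so no atropisomers are considered.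

**Route**

Step 1
Reactants: 1 5-bromo-1,2,3-trimethoxybenzene
Product: 2 6-bromo-2,3,4-trimethoxybenzaldehyde
Conditions: Cl2CHOMe, TiCl4, CH2Cl2, −10 → 0 °C; then ice-water
Reagents that add atoms: dichloromethyl methyl ether, COC(Cl)Cl; water, O
Why: Rieche formylation (electrophilic aromatic substitution); the two free positions of 1 are equivalent and each lies ortho and para to a methoxy group, so a single aldehyde should form, with bromine ortho to the formyl group as the later couplings require.

Step 2
Reactants: 3 4-bromo-2,6-dimethoxyphenol; 2 6-bromo-2,3,4-trimethoxybenzaldehyde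
Product: 4 6-(4-bromo-2,6-dimethoxyphenoxy)-2,3,4-trimethoxybenzaldehyde
Conditions: CuI (10 mol %), K2CO3, pyridine, 100 °C, Ar
Reagents that add atoms: none
Why: Ullmann diaryl ether synthesis in which the ortho-formyl group speeds substitution of the C–Br bond of 2, while the unactivated C–Br bond para to oxygen in 3 and 4 should be left alone without an accelerating ligand; the most hindered ether type of the target is thus made once on simple monomers.

Step 3
Reactants: 5 5-chloro-2,3-dimethoxybenzaldehyde
Product: 7 5-chloro-2,3-dimethoxyphenol, via 5-chloro-2,3-dimethoxyphenyl formate 6 (not isolated)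
Conditions: mCPBA (1.3 equiv), CH2Cl2, 0 → 25 °C; aq. NaHCO3 wash; then K2CO3 (cat.), MeOH, 25 °C
Reagents that add atoms: mCPBA, O=C(OO)c1cccc(Cl)c1
Why: Baeyer–Villiger oxidation with migration of the ortho-methoxy-substituted aryl group gives the formate, which is methanolysed only after the peracid is gone; the aryl chloride is inert.

Step 4
Reactants: 7 5-chloro-2,3-dimethoxyphenol; 2 6-bromo-2,3,4-trimethoxybenzaldehyde
Product: 8 6-(5-chloro-2,3-dimethoxyphenoxy)-2,3,4-trimethoxybenzaldehyde (B–C aldehyde)
Conditions: CuI (10 mol %), K2CO3, pyridine, 100 °C, Ar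
Reagents that add atoms: none
Why: Ullmann diaryl ether synthesis at the formyl-activated C–Br bond of 2 forms the ether between ring B and ring C, and the ring-B C–Cl bond does not react with copper under these conditions.

Step 5
Reactants: 8 B–C aldehyde
Product: 10 6-(5-chloro-2,3-dimethoxyphenoxy)-2,3,4-trimethoxyphenol (B–C phenol), via B–C aryl formate 9 (not isolated)
Conditions: mCPBA (1.3 equiv), CH2Cl2, 0 → 25 °C; aq. NaHCO3 wash; then K2CO3 (cat.), MeOH, 25 °C
Reagents that add atoms: mCPBA, O=C(OO)c1cccc(Cl)c1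
Why: Baeyer–Villiger oxidation; the migrating aryl carbon is flanked by an aryloxy and a methoxy group and has a para methoxy group, so aryl migration should dominate, and a small excess of peracid at low temperature spares the electron-rich rings.

Step 6
Reactants: 10 B–C phenol; 4 6-(4-bromo-2,6-dimethoxyphenoxy)-2,3,4-trimethoxybenzaldehyde
Product: 11 B–C–D–E tetramer aldehyde (chlorine on ring B, formyl on ring E, ten methoxy groups)
Conditions: CuI (20 mol %), picolinic acid (40 mol %), K3PO4, DMSO, 100 °C, Ar
Reagents that add atoms: none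
Why: Ligand-accelerated Ullmann ether synthesis (CuI/picolinic acid, a system suited to 2,6-disubstituted phenols): the hindered ring-C phenoxide of 10 meets a C–Br bond flanked by two hydrogens, the ring-B C–Cl bond is not touched by copper at this temperature, and the non-enolisable formyl group of 4 is carried through for step 7.

Step 7
Reactants: 11 B–C–D–E tetramer aldehyde
Product: 13 B–C–D–E tetramer phenol (free hydroxyl on ring E), via tetramer aryl formate 12 (not isolated)
Conditions: mCPBA (1.3 equiv), CH2Cl2, 0 → 25 °C; aq. NaHCO3 wash; then K2CO3 (cat.), MeOH, 25 °C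
Reagents that add atoms: mCPBA, O=C(OO)c1cccc(Cl)c1
Why: Baeyer–Villiger oxidation of a 2-aryloxy-6-methoxybenzaldehyde, as in step 5, followed by formate methanolysis.

Step 8
Reactants: 13 B–C–D–E tetramer phenol; 4 6-(4-bromo-2,6-dimethoxyphenoxy)-2,3,4-trimethoxybenzaldehyde
Product: 14 B–G hexamer aldehyde (chlorine on ring B, formyl on ring G, fifteen methoxy groups)
Conditions: CuI (20 mol %), picolinic acid (40 mol %), K3PO4, DMSO, 100 °C, Ar
Reagents that add atoms: none
Why: The same ligand-accelerated Ullmann ether synthesis as in step 6, adding rings F and G in one operation through the unhindered C–Br bond of block 4.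

Step 9
Reactants: 14 B–G hexamer aldehyde
Product: 16 B–G hexamer phenol (free hydroxyl on ring G), via hexamer aryl formate 15 (not isolated)
Conditions: mCPBA (1.3 equiv), CH2Cl2, 0 → 25 °C; aq. NaHCO3 wash; then K2CO3 (cat.), MeOH, 25 °C
Reagents that add atoms: mCPBA, O=C(OO)c1cccc(Cl)c1
Why: Baeyer–Villiger oxidation and formate methanolysis as in steps 5 and 7.

Step 10
Reactants: 16 B–G hexamer phenol; 1 5-bromo-1,2,3-trimethoxybenzene
Product: 17 B–H heptamer chloride (chlorine on ring B, eighteen methoxy groups)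
Conditions: 1 (3 equiv), CuI (20 mol %), picolinic acid (40 mol %), K3PO4, DMSO, 110 °C, Ar
Reagents that add atoms: none
Why: Ligand-accelerated Ullmann ether synthesis of the hindered ring-G phenoxide with a cheap, unhindered aryl bromide used in excess caps the chain with ring H.

Step 11
Reactants: 17 B–H heptamer chloride
Product: 18 B–H heptamer phenol (free hydroxyl on ring B)
Conditions: Pd2(dba)3 (2 mol %), 2-di-tert-butylphosphino-2′,4′,6′-triisopropylbiphenyl (tBuXPhos, 8 mol %), KOH (4 equiv), 1,4-dioxane/H2O, 100 °C; then 1 M HCl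
Reagents that add atoms: potassium hydroxide, [K+].[OH-]
Why: Palladium-catalysed hydroxylation of an aryl chloride with KOH (C–O cross-coupling with a bulky biarylphosphine); the ring-B C–Cl bond is the only carbon–halogen bond of 17 and lies between two hydrogens, and aryl ethers are stable to hot aqueous hydroxide.

Step 12
Reactants: 18 B–H heptamer phenol; 19 dimethyl chloromalonate
Product: 20 dimethyl 2-(aryloxy)malonate (aryl = heptamer 18 bonded through its ring-B phenol oxygen)
Conditions: K2CO3, DMF, 50 °C
Reagents that add atoms: none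
Why: Williamson-type SN2 O-alkylation of the unhindered ring-B phenoxide by the doubly activated secondary chloride, the standard way to aryloxymalonates; the chloride is less prone to halophilic attack than the bromide, and methyl esters match those of 21 so that no mixed esters arise later.

Step 13
Reactants: 20 dimethyl 2-(aryloxy)malonate; 21 dimethyl 3-oxoglutarate
Product: 23 dimethyl 2,4,6-trihydroxy-5-(aryloxy)isophthalate (octamer, ring A as diester), via acyclic dioxoheptanedioate triester 22 (not isolated)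
Conditions: 21 (2 equiv), NaH (4 equiv), diglyme, 0 → 25 °C; then 130 °C with MeOH distilled off, Ar; then 1 M HCl
Reagents that add atoms: none
Why: The sodium enolate of 21 attacks one ester carbonyl of 20 through carbon (intermolecular Claisen acylation; 20 is in equilibrium with its own enolate and, at this temperature, possibly with the derived acylketene) to give triester 22, whose remaining CH2 enolate attacks the second malonate ester and expels methoxide, after which the cyclohexane-1,3,5-trione enolises to the aromatic ring. The closest known reaction is the sodium-mediated condensation of dialkyl malonates with dialkyl 3-oxoglutarates to 2,4,6-trihydroxyisophthalates, the laboratory copy of the triketide cyclisation that gives phloroglucinol. Ring A closes by a 6-(enolendo)-exo-trig Dieckmann-type attack, so that the two new C–C bonds join positions 2 and 3 and positions 6 and 5 of ring A, and no stereocentre is created. The step needs C- over O-acylation and cross- over self-condensation: all acyl transfers are reversible whereas formation of the phloroglucinolate salt is not, 21 is used in excess so that its self-condensation (small polar by-products) does not starve 20, and both partners are symmetrical so that only one ring constitution can arise. Because the aryloxy group already sits on the malonate carbon, the ether at the carbon flanked by two hydroxyls is carried in and not made by coupling, and the six diaryl ether bonds and eighteen methyl ethers of 20 are inert to alkoxide.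

Step 14
Reactants: 23 dimethyl 2,4,6-trihydroxy-5-(aryloxy)isophthalate
Product: 25 2-(aryloxy)benzene-1,3,5-triol (octamer, free ring-A triol, eighteen methoxy groups), via 2,4,6-trihydroxy-5-(aryloxy)isophthalic acid 24 (not isolated)
Conditions: 2 M KOH (aq, degassed), 1,4-dioxane, 90 °C, Ar; then 2 M HCl to pH 1, 60 °C
Reagents that add atoms: none
Why: Ester saponification followed by decarboxylation of a 2,4,6-trihydroxyisophthalic acid, which loses CO2 readily through ipso-protonation of its keto tautomer; methyl and diaryl ethers are untouched and exclusion of air protects the ring-A triol.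

Step 15
Reactants: 25 2-(aryloxy)benzene-1,3,5-triol
Product: 26 CNP0175816.0 (target)
Conditions: BBr3 (40 equiv), CH2Cl2, −78 → 25 °C, Ar; then degassed H2O, 0 °C; Sephadex LH-20 with degassed MeOH
Reagents that add atoms: none
Why: Lewis acid-mediated cleavage of aryl methyl ethers with BBr3 (bromide SN2 at methyl after O–B complexation); diaryl ether bonds are not cleaved and there is no stereocentre or acid-labile group, so a large excess can be used.

**Compound list**
1 | 5-bromo-1,2,3-trimethoxybenzene | COc1cc(Br)cc(OC)c1OC | starting material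
2 | 6-bromo-2,3,4-trimethoxybenzaldehyde | O=Cc1c(Br)cc(OC)c(OC)c1OC | intermediate
3 | 4-bromo-2,6-dimethoxyphenol | COc1cc(Br)cc(OC)c1O | starting material
4 | 6-(4-bromo-2,6-dimethoxyphenoxy)-2,3,4-trimethoxybenzaldehyde (two-ring block for rings D/E and F/G) | O=Cc1c(Oc2c(OC)cc(Br)cc2OC)cc(OC)c(OC)c1OC | intermediate
5 | 5-chloro-2,3-dimethoxybenzaldehyde | O=Cc1cc(Cl)cc(OC)c1OC | starting material
6 | 5-chloro-2,3-dimethoxyphenyl formate (not isolated) | O=COc1cc(Cl)cc(OC)c1OC | intermediate
7 | 5-chloro-2,3-dimethoxyphenol | Oc1cc(Cl)cc(OC)c1OC | intermediate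
8 | 6-(5-chloro-2,3-dimethoxyphenoxy)-2,3,4-trimethoxybenzaldehyde (B–C aldehyde) | COc1cc(Cl)cc(Oc2cc(OC)c(OC)c(OC)c2C=O)c1OC | intermediate
9 | 6-(5-chloro-2,3-dimethoxyphenoxy)-2,3,4-trimethoxyphenyl formate (not isolated) | COc1cc(Cl)cc(Oc2cc(OC)c(OC)c(OC)c2OC=O)c1OC | intermediate
10 | 6-(5-chloro-2,3-dimethoxyphenoxy)-2,3,4-trimethoxyphenol (B–C phenol) | COc1cc(Cl)cc(Oc2cc(OC)c(OC)c(OC)c2O)c1OC | intermediate
11 | B–C–D–E tetramer aldehyde (10 bonded through its phenol oxygen to the former C–Br carbon of ring D of block 4; formyl on ring E) | COc1cc(Cl)cc(Oc2cc(OC)c(OC)c(OC)c2Oc2cc(OC)c(Oc3cc(OC)c(OC)c(OC)c3C=O)c(OC)c2)c1OC | intermediate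
12 | B–C–D–E tetramer aryl formate (formyloxy on ring E; not isolated) | COc1cc(Cl)cc(Oc2cc(OC)c(OC)c(OC)c2Oc2cc(OC)c(Oc3cc(OC)c(OC)c(OC)c3OC=O)c(OC)c2)c1OC | intermediate
13 | B–C–D–E tetramer phenol (free hydroxyl on ring E) | COc1cc(Cl)cc(Oc2cc(OC)c(OC)c(OC)c2Oc2cc(OC)c(Oc3cc(OC)c(OC)c(OC)c3O)c(OC)c2)c1OC | intermediate
14 | B–G hexamer aldehyde (13 bonded through its ring-E phenol oxygen to the former C–Br carbon of ring F of a second block 4; formyl on ring G) | COc1cc(Cl)cc(Oc2cc(OC)c(OC)c(OC)c2Oc2cc(OC)c(Oc3cc(OC)c(OC)c(OC)c3Oc3cc(OC)c(Oc4cc(OC)c(OC)c(OC)c4C=O)c(OC)c3)c(OC)c2)c1OC | intermediate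
15 | B–G hexamer aryl formate (formyloxy on ring G; not isolated) | COc1cc(Cl)cc(Oc2cc(OC)c(OC)c(OC)c2Oc2cc(OC)c(Oc3cc(OC)c(OC)c(OC)c3Oc3cc(OC)c(Oc4cc(OC)c(OC)c(OC)c4OC=O)c(OC)c3)c(OC)c2)c1OC | intermediate
16 | B–G hexamer phenol (free hydroxyl on ring G) | COc1cc(Cl)cc(Oc2cc(OC)c(OC)c(OC)c2Oc2cc(OC)c(Oc3cc(OC)c(OC)c(OC)c3Oc3cc(OC)c(Oc4cc(OC)c(OC)c(OC)c4O)c(OC)c3)c(OC)c2)c1OC | intermediate
17 | B–H heptamer chloride (16 bonded through its ring-G phenol oxygen to a 3,4,5-trimethoxyphenyl ring H; chlorine on ring B) | COc1cc(Cl)cc(Oc2cc(OC)c(OC)c(OC)c2Oc2cc(OC)c(Oc3cc(OC)c(OC)c(OC)c3Oc3cc(OC)c(Oc4cc(OC)c(OC)c(OC)c4Oc4cc(OC)c(OC)c(OC)c4)c(OC)c3)c(OC)c2)c1OC | intermediate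
18 | B–H heptamer phenol (free hydroxyl on ring B; eighteen methoxy groups) | COc1cc(O)cc(Oc2cc(OC)c(OC)c(OC)c2Oc2cc(OC)c(Oc3cc(OC)c(OC)c(OC)c3Oc3cc(OC)c(Oc4cc(OC)c(OC)c(OC)c4Oc4cc(OC)c(OC)c(OC)c4)c(OC)c3)c(OC)c2)c1OC | intermediate
19 | dimethyl chloromalonate | COC(=O)C(Cl)C(=O)OC | starting material
20 | dimethyl 2-(aryloxy)malonate, aryl = heptamer 18 bonded through its ring-B phenol oxygen | COC(=O)C(C(=O)OC)Oc2cc(OC)c(OC)c(Oc3cc(OC)c(OC)c(OC)c3Oc3cc(OC)c(Oc4cc(OC)c(OC)c(OC)c4Oc4cc(OC)c(Oc5cc(OC)c(OC)c(OC)c5Oc5cc(OC)c(OC)c(OC)c5)c(OC)c4)c(OC)c3)c2 | intermediate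
21 | dimethyl 3-oxoglutarate | COC(=O)CC(=O)CC(=O)OC | starting material
22 | dimethyl 2-(aryloxy)-4-(methoxycarbonyl)-3,5-dioxoheptanedioate (first Claisen product; not isolated) | COC(=O)CC(=O)C(C(=O)OC)C(=O)C(C(=O)OC)Oc2cc(OC)c(OC)c(Oc3cc(OC)c(OC)c(OC)c3Oc3cc(OC)c(Oc4cc(OC)c(OC)c(OC)c4Oc4cc(OC)c(Oc5cc(OC)c(OC)c(OC)c5Oc5cc(OC)c(OC)c(OC)c5)c(OC)c4)c(OC)c3)c2 | intermediate
23 | dimethyl 2,4,6-trihydroxy-5-(aryloxy)isophthalate (octamer, ring A as diester) | COC(=O)c1c(O)c(C(=O)OC)c(O)c(Oc2cc(OC)c(OC)c(Oc3cc(OC)c(OC)c(OC)c3Oc3cc(OC)c(Oc4cc(OC)c(OC)c(OC)c4Oc4cc(OC)c(Oc5cc(OC)c(OC)c(OC)c5Oc5cc(OC)c(OC)c(OC)c5)c(OC)c4)c(OC)c3)c2)c1O | intermediate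
24 | 2,4,6-trihydroxy-5-(aryloxy)isophthalic acid (not isolated) | OC(=O)c1c(O)c(C(=O)O)c(O)c(Oc2cc(OC)c(OC)c(Oc3cc(OC)c(OC)c(OC)c3Oc3cc(OC)c(Oc4cc(OC)c(OC)c(OC)c4Oc4cc(OC)c(Oc5cc(OC)c(OC)c(OC)c5Oc5cc(OC)c(OC)c(OC)c5)c(OC)c4)c(OC)c3)c2)c1O | intermediate
25 | 2-(aryloxy)benzene-1,3,5-triol (octamer, free ring-A triol, eighteen methoxy groups) | Oc1cc(O)c(Oc2cc(OC)c(OC)c(Oc3cc(OC)c(OC)c(OC)c3Oc3cc(OC)c(Oc4cc(OC)c(OC)c(OC)c4Oc4cc(OC)c(Oc5cc(OC)c(OC)c(OC)c5Oc5cc(OC)c(OC)c(OC)c5)c(OC)c4)c(OC)c3)c2)c(O)c1 | intermediate
26 | CNP0175816.0 (octamer, twenty-one free hydroxyls) | Oc1cc(O)c(Oc2cc(O)c(O)c(Oc3cc(O)c(O)c(O)c3Oc3cc(O)c(Oc4cc(O)c(O)c(O)c4Oc4cc(O)c(Oc5cc(O)c(O)c(O)c5Oc5cc(O)c(O)c(O)c5)c(O)c4)c(O)c3)c2)c(O)c1 | target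

**Step count**
Total step count: 15.
Longest linear sequence: 13 steps (5 → 26 through steps 3–15; the same length from 1 through steps 1 and 4–15).

**Steps most likely to fail**

First, step 13 (ring-A closure). The first C-acylation may be outrun by self-condensation of the oxoglutarate or diverted to O-acylation and pyranone formation, while the aryloxymalonate rests as its unreactive sodium enolate. The fallback sets out from 18 and builds ring A by the coupling/oxidation chemistry already used in the route. Heptamer phenol 18 is coupled with commercial 4-bromo-3,5-dimethoxybenzaldehyde, whose bromide is para to the formyl group (CuI, picolinic acid, K3PO4, DMSO, 110 °C), to give the octamer aldehyde F1. Baeyer–Villiger oxidation (mCPBA, CH2Cl2) gives the octamer aryl formate F2, and methanolysis (K2CO3, MeOH) gives the octamer phenol F3, in which ring A is a 4-aryloxy-3,5-dimethoxyphenol. BBr3 cleavage of its twenty methyl ethers under the conditions of step 15 returns to the route at 26.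

Second, step 8 (hexamer-forming coupling). The di-ortho-substituted phenoxide may couple too slowly with the unactivated, electron-rich aryl bromide, leaving time for protodebromination of 4 or exchange of its formyl-activated aryloxy group. The fallback sets out from 13 and uses only formyl-activated bromides. Phenol 13 is coupled with commercial 4-bromo-2,6-dimethoxybenzaldehyde (bromide para to formyl, no ortho substituent; CuI, picolinic acid, K3PO4, DMSO, 90 °C) to give the B–F pentamer aldehyde F4. mCPBA gives the pentamer aryl formate F5 and methanolysis the pentamer phenol F6, whose ring-F hydroxyl is flanked by two methoxy groups. Coupling of F6 with 2 under the conditions of step 2 (formyl-activated C–Br) returns to the route at 14.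

Third, step 15 (global demethylation). Some of the eighteen methyl ethers may resist cleavage, and the pyrogallol-type rings may oxidise during aqueous isolation. The fallback sets out from 25. After the BBr3 treatment and quench, the crude polyphenol is not purified but acetylated at once (Ac2O, pyridine, DMAP, Ar) to the henicosaacetate F7. This compound should be stable to air and chromatographable on silica, which would also separate under-cleaved material. Deacetylation (NaOMe cat., degassed MeOH, 0 °C, Ar; then acidic ion-exchange resin) returns to the route at 26.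

**Further compounds**
F1 | step 13 | octamer aldehyde: 4-(aryloxy)-3,5-dimethoxybenzaldehyde, aryl = heptamer 18 bonded through its ring-B phenol oxygen | O=Cc1cc(OC)c(Oc2cc(OC)c(OC)c(Oc3cc(OC)c(OC)c(OC)c3Oc3cc(OC)c(Oc4cc(OC)c(OC)c(OC)c4Oc4cc(OC)c(Oc5cc(OC)c(OC)c(OC)c5Oc5cc(OC)c(OC)c(OC)c5)c(OC)c4)c(OC)c3)c2)c(OC)c1
F2 | step 13 | octamer aryl formate: 4-(aryloxy)-3,5-dimethoxyphenyl formate | O=COc1cc(OC)c(Oc2cc(OC)c(OC)c(Oc3cc(OC)c(OC)c(OC)c3Oc3cc(OC)c(Oc4cc(OC)c(OC)c(OC)c4Oc4cc(OC)c(Oc5cc(OC)c(OC)c(OC)c5Oc5cc(OC)c(OC)c(OC)c5)c(OC)c4)c(OC)c3)c2)c(OC)c1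
F3 | step 13 | octamer phenol: 4-(aryloxy)-3,5-dimethoxyphenol (twenty methoxy groups) | Oc1cc(OC)c(Oc2cc(OC)c(OC)c(Oc3cc(OC)c(OC)c(OC)c3Oc3cc(OC)c(Oc4cc(OC)c(OC)c(OC)c4Oc4cc(OC)c(Oc5cc(OC)c(OC)c(OC)c5Oc5cc(OC)c(OC)c(OC)c5)c(OC)c4)c(OC)c3)c2)c(OC)c1
F4 | step 8 | B–F pentamer aldehyde (13 bonded through its ring-E phenol oxygen to a 4-formyl-3,5-dimethoxyphenyl ring F) | COc1cc(Cl)cc(Oc2cc(OC)c(OC)c(OC)c2Oc2cc(OC)c(Oc3cc(OC)c(OC)c(OC)c3Oc3cc(OC)c(C=O)c(OC)c3)c(OC)c2)c1OC
F5 | step 8 | B–F pentamer aryl formate (formyloxy on ring F) | COc1cc(Cl)cc(Oc2cc(OC)c(OC)c(OC)c2Oc2cc(OC)c(Oc3cc(OC)c(OC)c(OC)c3Oc3cc(OC)c(OC=O)c(OC)c3)c(OC)c2)c1OC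
F6 | step 8 | B–F pentamer phenol (free hydroxyl on ring F) | COc1cc(Cl)cc(Oc2cc(OC)c(OC)c(OC)c2Oc2cc(OC)c(Oc3cc(OC)c(OC)c(OC)c3Oc3cc(OC)c(O)c(OC)c3)c(OC)c2)c1OC
F7 | step 15 | henicosaacetate of 26 (all twenty-one hydroxyls acetylated) | CC(=O)Oc1cc(OC(C)=O)c(Oc2cc(OC(C)=O)c(OC(C)=O)c(Oc3cc(OC(C)=O)c(OC(C)=O)c(OC(C)=O)c3Oc3cc(OC(C)=O)c(Oc4cc(OC(C)=O)c(OC(C)=O)c(OC(C)=O)c4Oc4cc(OC(C)=O)c(Oc5cc(OC(C)=O)c(OC(C)=O)c(OC(C)=O)c5Oc5cc(OC(C)=O)c(OC(C)=O)c(OC(C)=O)c5)c(OC(C)=O)c4)c(OC(C)=O)c3)c2)c(OC(C)=O)c1
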